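**Target:** (2S)-5,7-dihydroxy-2-[4-hydroxy-3-prenylphenyl]-6,8-diprenylchroman-4-one (22), where prenyl is 3-methylbut-2-en-1-yl. C2 is S in the target SMILES, and the carbinol carbon of 17 has the same spatial arrangement and the same descriptor.

**Remarks on the chemistry**
- Naming of the aryne precursor: in 10 the silicon-bearing carbon lies between the triflate-bearing carbon and a MOM ether, and the triflate-bearing carbon lies next to a prenyl group. The correct name is therefore 3,5-bis(methoxymethoxy)-2,4-diprenyl-6-(trimethylsilyl)phenyl triflate. The locant set 2,4-bis(methoxymethoxy)-3,5-diprenyl would describe a 1,2,4-trioxygenated ring that a phloroglucinol cannot give, and is not used.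
- Design change in the ring A branch: the bromotriol 4 cannot be doubly protected selectively, because its two hydroxyls beside bromine are equivalent and both more reactive than the third. The two MOM ethers of 10 are therefore put on after the O-to-C silyl shift, which differentiates the oxygens by itself.
- Assumption: the (S)-carbinol of 17 is made by asymmetric transfer hydrogenation of β-keto ester 15 and not by an acetate aldol, so 4-hydroxyacetophenone and dimethyl carbonate serve as starting materials; the sense of induction of this reduction is secure, at the cost of one step in that branch.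

## Structural features

The target is a flavanone: benzene ring A is fused through C4a–C8a to the dihydropyranone ring C (O1, C2, C3, C4), and aryl ring B is attached at C2. Ring A is hexasubstituted, with oxygen on C5, C7 and C8a in a phloroglucinol pattern, prenyl groups on C6 and C8, and the C4 acyl carbon on C4a; ring B carries a 4'-hydroxyl and a 3'-prenyl group. C2 is the only stereocentre and has no stereogenic neighbour. It is benzylic to an electron-rich ring and β to the C4 carbonyl, so base can open ring C by retro-oxa-Michael reaction to an achiral chalcone, and acid can ionise the C2–O1 bond. The three prenyl alkenes are the other fragile elements: each lies ortho to a phenol and is exposed to acid-induced chroman formation, to electrophilic halogen, to hydrogenation and to oxidants. The real difficulty is twofold: a ring A in which every position is defined and the two oxygens flanking C4a are told apart, and a union of ring A with C2 that never passes through the chalcone. The key step exploits the ortho relation of O1 (on C8a) and the C4 carbonyl (on C4a): both can be delivered to a C4a≡C8a aryne by one partner that is nucleophilic at oxygen and electrophilic at carbon, and the C5 oxygen, which flanks C4a only, polarises that aryne in the required sense.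

## Logic of the disconnections

22 ⇒ 21. The three phenolic O–H bonds are traced back to O–CH2 acetal bonds. Free phenoxides would intercept the aryne and would make ring C open under base; the gain is a key step without any acidic proton. The forward step must cleave three acetals without adding the phenols to the neighbouring prenyl alkenes and without ionising C2.

21 ⇒ 10 + 17 (through 19 and 18). O1–C8a and C4–C4a are cut together. Both bonds end on adjacent carbons of ring A, so the cut removes ring C in one operation, divides the molecule into halves of similar size, and leaves C2 in an open-chain piece where it is easy to control. The forward step demands attack of oxygen at C8a and not at C4a, acylation of the C4a carbanion before it is protonated, and a lifetime of 18 long enough to meet 19.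

17 ⇒ 16. The O–Si bond is cut. Silicon stands in for the hydroxyl proton so that the fluoride that unmasks 19 also releases the alkoxide in a medium without proton donors. The forward step is simple, but 17 must be handled without hydrolysis.

16 ⇒ 15. The C2–H bond is cut, carbinol to ketone. The stereocentre becomes a prochiral aryl ketone, the substrate class for which catalytic transfer hydrogenation has a secure sense of induction. The forward step must deliver hydride to one face and leave the alkene, ester and acetal alone.

15 ⇒ 13 + 14. The C3–C4 bond is cut. C4 then comes from a one-carbon electrophile and the rest from an aryl methyl ketone. The forward step needs C-acylation of the enolate and an excess of base to hold the product as its enolate.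

13 ⇒ 12 ⇒ 11 + 2. The O–CH2 acetal bond and then the C3'–CH2 bond of the ring B prenyl group are cut. This reaches two commercial compounds. The forward alkylation must occur at carbon ortho to oxygen in competition with O-alkylation.

10 ⇒ 9. Two O–CH2 acetal bonds are cut. The acetals are the last operation of this branch because the oxygen that becomes the triflate is singled out by the silyl shift and not by selective protection. The forward step must alkylate two hindered phenols under a base too weak to push silicon from carbon to oxygen.

9 ⇒ 5 (through 8, 7 and 6). The O–S bond of the triflate is cut, the C4a–Si bond is returned to an O–Si bond, C4a–Li is traced to C4a–Br, and the two free hydroxyls are traced to silyl ethers. In 5 the two oxygens beside the bromine-bearing carbon are equivalent, and a single carbanion can take silicon from only one of them, so the reaction itself breaks the symmetry. The gain is a mirror-symmetric precursor. The forward step needs halogen–metal exchange faster than attack of the organolithium at silicon, and triflation of a hindered phenoxide.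

5 ⇒ 4 ⇒ 3. Three O–Si bonds and then the C4a–Br bond are cut. This leads back to a triol with one free ring position. The forward bromination must take place at ring carbon and not at the alkenes.

3 ⇒ 1 + 2. The two ring–CH2 bonds at C6 and C8 are cut. Both prenyl groups then come from one reagent and ring A from a symmetric triol. The forward step must favour C- over O-alkylation and stop at two groups.

## Other disconnections considered

Alternative 1: The cut is C4a–C8a, so ring A itself is the ring that is made. In the forward direction the open-chain 3,5,7-trioxo ester A2, which already carries both prenyl groups (on the future C6 and C8) and a silyl-protected (R)-carbinol at the future C2, is enolised by Mg(OMe)2 in methanol. C4a adds to the ester carbonyl C8a, methanol is lost and the ring tautomerises to the acylphloroglucinol A1. Desilylation, Mitsunobu closure of O1–C2 with inversion, and loss of the ring B MOM ether would then give 22.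
- In its favour: ring A is born with all six substituents, with no substitution on an aromatic ring. A1 is symmetric about the acyl group, so either ortho hydroxyl closes ring C and the differentiation that the chosen route must achieve in step 4 is not needed; on this point the alternative is better. The ring C closure is a known reaction type whereas step 11 is not; on this point it is also better.
- Against it: A2 has to be assembled by polyanion acylations that include two α-prenylated 1,3-dicarbonyl units, which is a long linear sequence. Poly-β-carbonyl esters fold by aldol reaction and by O-acylation to pyranones as readily as by Claisen condensation, and the branched C6 and C8 positions slow the enolisation that leads to the wanted mode. The β-silyloxy ketone is exposed to methoxide and can eliminate to the enone. The Mitsunobu step must invert a carbinol that is benzylic to an alkoxy-substituted ring, where ionisation erodes configuration.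
- Comparison: in structure both plans reach the same ring A pattern, the alternative by construction and the chosen plan from a preformed benzene. In mechanism the alternative uses only precedented reaction types but depends on a mode of folding that the substrate does not control, whereas the chosen plan rests on one unprecedented step whose regiochemistry the substrate does control. In step economy the alternative is the poorer: the chain alone should need about as many linear steps as the longest sequence of the chosen route, and three more follow.

Alternative 2: The cuts are C2–C3 and O1–C8a, made before ring A exists. In the forward direction the ring B aldehyde A4 and Danishefsky's diene A5 combine under a Ti(OiPr)4–BINOL catalyst, and acid work-up eliminates methanol to give the dihydropyranone A3 with C2 set.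
- In its favour: catalytic enantioselective hetero-Diels–Alder reactions of aromatic aldehydes are well established and either catalyst enantiomer can be chosen. As a stereocentre-forming step it is as well founded as step 9, so the two plans are equal on this point. A3 should be reached in fewer steps than 17, which is a point for the alternative.
- Against it: after the key step the hexasubstituted ring A, which is the main difficulty, is still wholly absent. It must be grown on the C4a=C8a enol ether: four carbons, two oxygens and two prenyl groups, followed by aromatisation. No short benzannulation that delivers this pattern on a 2,3-dihydropyran-4-one is at hand, and every basic or Lewis acidic operation on A3 risks opening of the β-alkoxy enone with loss of C2.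
- Comparison: in structure the chosen plan brings ring A complete to the key step and the alternative leaves it to the end. In mechanism the key step of the alternative is the safer of the two, but the steps after it are the uncertain ones, so the risk is moved and not removed. In step economy the alternative has low convergence and presumably eight or more steps after A3, against one step after the key step of the chosen route.

Alternative 3: The cut is C2–C3. In the forward direction the diazoketone A7, whose ring A carries the diazoacetyl group on C4a and the ring B arylmethyl group as a benzyl ether on the C8a oxygen, is decomposed by Rh2(PTTL)4, in the enantiomer that leads to the 2S series. The carbenoid carbon C3 inserts into one of the two enantiotopic benzylic C–H bonds, closing ring C and setting C2 in the tri-O-TBS flavanone A6.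
- In its favour: the two halves are joined beforehand by a plain Williamson etherification, and the C–H bond is activated by the ether oxygen and by the aryl ring. The ring closure runs under neutral conditions, so the flavanone is not exposed to base when it forms; on this point the alternative is better than step 11. The stereocentre is made by the catalyst in the ring-closing step, so either enantiomer would come from one precursor; this is equal to or better than the chosen plan. The number of steps should be of the same order, so the plans are equal there.
- Against it: an ortho-alkoxy diazoketone offers the carbenoid the ether oxygen at a five-atom distance, and oxonium ylide formation followed by a Stevens benzyl shift to a benzofuran-3-one normally outruns insertion to a six-membered ring. Three prenyl alkenes and the ring B arene invite cyclopropanation and ring expansion. Enantioselective insertion of acceptor-only carbenoids is modest at best. A7 needs a ring A in which the C8a oxygen is benzylated and the C5 oxygen silylated, which is the same differentiation of two equivalent oxygens, now without the silyl shift that solves it. The final desilylation needs fluoride, which is basic towards a flavanone.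
- Comparison: in structure both plans need the same differentiated ring A. In mechanism the chosen plan has one real unknown (an aliphatic alkoxide as aryne partner) with substrate-controlled regiochemistry, while the alternative has a known reaction type working against a known and faster competing pathway. In step economy the two are comparable.

Key step: step 11

## Steps

Step 1
Reactants: 1 phloroglucinol (benzene-1,3,5-triol); 2 prenyl bromide (1-bromo-3-methylbut-2-ene)
Product: 3 2,4-diprenylphloroglucinol
Conditions: 2 (2.0 equiv), 10% aq. KOH, 0 °C to rt
Reagents that add atoms: none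
Why: Phenolate C-alkylation: in water the oxygens of the phloroglucinol anion are solvated, so the allylic bromide is attacked by ring carbon; two equivalents give the 2,4-dialkylated triol, which rearomatises by tautomerisation and is separated from mono- and trialkylated material by chromatography.

Step 2
Reactants: 3 2,4-diprenylphloroglucinol
Product: 4 2-bromo-4,6-diprenylphloroglucinol
Conditions: NBS (1.0 equiv), CH2Cl2–THF, −78 °C, dark
Reagents that add atoms: N-bromosuccinimide, O=C1CCC(=O)N1Br
Why: Electrophilic aromatic bromination: the one remaining ring C–H lies between two hydroxyls and is far more nucleophilic than the trisubstituted alkenes, so one equivalent at low temperature should brominate the ring only.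

Step 3
Reactants: 4 2-bromo-4,6-diprenylphloroglucinol
Product: 5 2-bromo-4,6-diprenyl-1,3,5-tris(trimethylsilyloxy)benzene
Conditions: HMDS (3 equiv), THF, 65 °C; volatiles removed in vacuo
Reagents that add atoms: hexamethyldisilazane, C[Si](C)(C)N[Si](C)(C)C
Why: Exhaustive O-silylation of the three phenols; ammonia is the only by-product, so 5 is obtained by evaporation and used without contact with water.

Step 4
Reactants: 5 2-bromo-4,6-diprenyl-1,3,5-tris(trimethylsilyloxy)benzene
Product: 9 3,5-dihydroxy-2,4-diprenyl-6-(trimethylsilyl)phenyl triflate, via aryllithium 6 (not isolated), via lithium phenoxide 7 (not isolated), via bis(silyl ether) triflate 8 (not isolated)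
Conditions: n-BuLi (1.05 equiv), THF, −78 °C; Tf2O (1.1 equiv), −78 °C; aq. NaHCO3; then MeOH, citric acid (cat.), 0 °C
Reagents that add atoms: trifluoromethanesulfonic anhydride, O=S(=O)(OS(=O)(=O)C(F)(F)F)C(F)(F)F
Why: Bromine–lithium exchange gives 6, which undergoes the retro-Brook 1,3 O-to-C silyl shift to 7; one carbanion can take silicon from only one of its two equivalent neighbours, so the symmetry of 5 is broken without any selective protection. O-Triflation of the single phenoxide gives 8, and mild methanolysis cleaves the two remaining O–Si bonds but not the C–Si bond.

Step 5
Reactants: 9 3,5-dihydroxy-2,4-diprenyl-6-(trimethylsilyl)phenyl triflate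
Product: 10 3,5-bis(methoxymethoxy)-2,4-diprenyl-6-(trimethylsilyl)phenyl triflate
Conditions: MOMCl (3 equiv), DIPEA (4 equiv), CH2Cl2, 0 °C to rt
Reagents that add atoms: chloromethyl methyl ether, COCCl
Why: Williamson-type O-alkylation of both phenols to MOM ethers; an amine base in dichloromethane gives no free phenoxide, which should keep silicon on carbon and the triflate in place.

Step 6
Reactants: 11 4-hydroxyacetophenone; 2 prenyl bromide
Product: 12 4-hydroxy-3-prenylacetophenone
Conditions: 2 (1.1 equiv), 10% aq. KOH, 0 °C to rt
Reagents that add atoms: none
Why: Phenolate C-alkylation in water: the para position is blocked, so carbon attack occurs ortho to oxygen; the ortho-prenyl phenol is separated from O-alkylated and unchanged material by chromatography.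

Step 7
Reactants: 12 4-hydroxy-3-prenylacetophenone
Product: 13 4-(methoxymethoxy)-3-prenylacetophenone
Conditions: MOMCl, DIPEA, CH2Cl2, 0 °C to rt
Reagents that add atoms: chloromethyl methyl ether, COCCl
Why: Standard O-alkylation of a phenol to its MOM ether, a group that withstands NaH, formic acid–amine mixtures and fluoride.

Step 8
Reactants: 13 4-(methoxymethoxy)-3-prenylacetophenone; 14 dimethyl carbonate
Product: 15 methyl 3-[4-(methoxymethoxy)-3-prenylphenyl]-3-oxopropanoate
Conditions: NaH (2.5 equiv), 14 (5 equiv), THF, reflux; AcOH quench
Reagents that add atoms: none
Why: Crossed Claisen condensation: the ketone enolate is C-methoxycarbonylated by dimethyl carbonate, and deprotonation of the β-keto ester pulls the equilibrium over.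

Step 9
Reactants: 15 methyl 3-[4-(methoxymethoxy)-3-prenylphenyl]-3-oxopropanoate
Product: 16 methyl (S)-3-hydroxy-3-[4-(methoxymethoxy)-3-prenylphenyl]propanoate
Conditions: RuCl[(S,S)-TsDPEN](p-cymene) (1 mol%), HCO2H–Et3N (5:2), rt to 40 °C
Reagents that add atoms: none
Why: Noyori asymmetric transfer hydrogenation of an aryl ketone: hydride and proton are delivered through the six-membered bifunctional transition state with the aryl group held against the arene ligand, and the (S,S) ligand is the one that gives (S)-carbinols from aryl ketones of this priority pattern, so C2 is set here as S. Isolated alkenes, the ester and the acetal are inert to this catalyst.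

Step 10
Reactants: 16 methyl (S)-3-hydroxy-3-[4-(methoxymethoxy)-3-prenylphenyl]propanoate
Product: 17 methyl (S)-3-[4-(methoxymethoxy)-3-prenylphenyl]-3-(trimethylsilyloxy)propanoate
Conditions: TMSCl (1.2 equiv), imidazole (1.5 equiv), CH2Cl2, 0 °C; filtration through basic alumina
Reagents that add atoms: chlorotrimethylsilane, C[Si](C)(C)Cl
Why: O-Silylation of the secondary alcohol; the trimethylsilyl ether is chosen because fluoride cleaves it at a rate comparable to that of aryne release, and it is freed of salts without aqueous work-up and used at once.

Step 11
Reactants: 10 3,5-bis(methoxymethoxy)-2,4-diprenyl-6-(trimethylsilyl)phenyl triflate; 17 methyl (S)-3-[4-(methoxymethoxy)-3-prenylphenyl]-3-(trimethylsilyloxy)propanoate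
Product: 21 (2S)-5,7-bis(methoxymethoxy)-2-[4-(methoxymethoxy)-3-prenylphenyl]-6,8-diprenylchroman-4-one, via cesium alkoxide 18 (not isolated), via aryne 19 (not isolated), via aryl cesium adduct 20 (not isolated)
Conditions: CsF (4 equiv), 18-crown-6 (1 equiv), THF, 0 °C to rt, 10 (1.3 equiv) added slowly; AcOH quench at 0 °C
Reagents that add atoms: none
Why: Proposed new method: fluoride attacks the O–Si bond of 17 to give alkoxide 18 and the C–Si bond of 10, with loss of triflate, to give aryne 19; 18 adds through oxygen to C8a of 19, and the C4a carbanion of 20 closes ring C by 6-exo-trig addition–elimination at the ester carbonyl with loss of methoxide. The closest known reaction type is the fluoride-induced annulation of arynes with salicylate esters to xanthones; the new element is a secondary aliphatic alkoxide, released from its silyl ether, as the oxygen partner. No stereocentre is created: C2 comes from 17 and keeps its S configuration because the C2–O bond is never broken and no enone lies on the path. The step needs attack at C8a and not at C4a, which the inductively withdrawing C5 MOM ether beside C4a secures by distorting the aryne so that the nucleophile enters at the remote carbon and the charge develops next to oxygen; this bias should outweigh the modest hindrance of the C8 prenyl group. It also needs the alkoxide to reach the aryne before retro-aldol cleavage and before an ene reaction of the aryne with a prenyl group, which is why both partners are unmasked by one reagent, cold, in an aprotic medium, with 10 added slowly. THF is preferred to acetonitrile so that no C–H acid protonates 20 before it acylates, and the acidic quench removes methoxide before it can open ring C.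

Step 12
Reactants: 21 (2S)-5,7-bis(methoxymethoxy)-2-[4-(methoxymethoxy)-3-prenylphenyl]-6,8-diprenylchroman-4-one
Product: 22 (2S)-5,7-dihydroxy-2-[4-hydroxy-3-prenylphenyl]-6,8-diprenylchroman-4-one
Conditions: 1 M HCl in MeOH, 35 °C
Reagents that add atoms: none
Why: Acid-catalysed solvolysis of the three MOM acetals to dimethoxymethane; the C5 ether, peri to the carbonyl, should go first, and dilute acid at mild temperature is the usual way to spare ortho-prenyl phenols. No base is present, so ring C should not open and C2 should keep its configuration.

## Compound list

1 | phloroglucinol (benzene-1,3,5-triol) | Oc1cc(O)cc(O)c1 | starting material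
2 | prenyl bromide (1-bromo-3-methylbut-2-ene) | CC(C)=CCBr | starting material
3 | 2,4-bis(3-methylbut-2-en-1-yl)benzene-1,3,5-triol (2,4-diprenylphloroglucinol) | Oc1cc(O)c(CC=C(C)C)c(O)c1CC=C(C)C | intermediate
4 | 2-bromo-4,6-bis(3-methylbut-2-en-1-yl)benzene-1,3,5-triol | Oc1c(Br)c(O)c(CC=C(C)C)c(O)c1CC=C(C)C | intermediate
5 | 2-bromo-4,6-diprenyl-1,3,5-tris(trimethylsilyloxy)benzene | C[Si](C)(C)Oc1c(Br)c(O[Si](C)(C)C)c(CC=C(C)C)c(O[Si](C)(C)C)c1CC=C(C)C | intermediate
6 | [3,5-diprenyl-2,4,6-tris(trimethylsilyloxy)phenyl]lithium | [Li]c1c(O[Si](C)(C)C)c(CC=C(C)C)c(O[Si](C)(C)C)c(CC=C(C)C)c1O[Si](C)(C)C | intermediate (not isolated)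
7 | lithium 2,4-diprenyl-6-(trimethylsilyl)-3,5-bis(trimethylsilyloxy)phenoxide | [Li+].[O-]c1c(CC=C(C)C)c(O[Si](C)(C)C)c(CC=C(C)C)c(O[Si](C)(C)C)c1[Si](C)(C)C | intermediate (not isolated)
8 | 2,4-diprenyl-6-(trimethylsilyl)-3,5-bis(trimethylsilyloxy)phenyl triflate | C[Si](C)(C)Oc1c(CC=C(C)C)c(O[Si](C)(C)C)c(CC=C(C)C)c(OS(=O)(=O)C(F)(F)F)c1[Si](C)(C)C | intermediate (not isolated)
9 | 3,5-dihydroxy-2,4-diprenyl-6-(trimethylsilyl)phenyl triflate | Oc1c(CC=C(C)C)c(O)c(CC=C(C)C)c(OS(=O)(=O)C(F)(F)F)c1[Si](C)(C)C | intermediate
10 | 3,5-bis(methoxymethoxy)-2,4-diprenyl-6-(trimethylsilyl)phenyl triflate | C[Si](C)(C)c1c(OCOC)c(CC=C(C)C)c(OCOC)c(CC=C(C)C)c1OS(=O)(=O)C(F)(F)F | intermediate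
11 | 4-hydroxyacetophenone | CC(=O)c1ccc(O)cc1 | starting material
12 | 1-[4-hydroxy-3-(3-methylbut-2-en-1-yl)phenyl]ethan-1-one | CC(=O)c1ccc(O)c(CC=C(C)C)c1 | intermediate
13 | 1-[4-(methoxymethoxy)-3-(3-methylbut-2-en-1-yl)phenyl]ethan-1-one | CC(=O)c1ccc(OCOC)c(CC=C(C)C)c1 | intermediate
14 | dimethyl carbonate | COC(=O)OC | starting material
15 | methyl 3-[4-(methoxymethoxy)-3-prenylphenyl]-3-oxopropanoate | COC(=O)CC(=O)c1ccc(OCOC)c(CC=C(C)C)c1 | intermediate
16 | methyl (S)-3-hydroxy-3-[4-(methoxymethoxy)-3-prenylphenyl]propanoate | CC(C)=CCc1cc([C@@H](O)CC(=O)OC)ccc1OCOC | intermediate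
17 | methyl (S)-3-[4-(methoxymethoxy)-3-prenylphenyl]-3-(trimethylsilyloxy)propanoate | CC(C)=CCc1cc([C@@H](O[Si](C)(C)C)CC(=O)OC)ccc1OCOC | intermediate
18 | cesium (S)-3-methoxy-1-[4-(methoxymethoxy)-3-prenylphenyl]-3-oxopropan-1-olate | CC(C)=CCc1cc([C@@H]([O-])CC(=O)OC)ccc1OCOC.[Cs+] | intermediate (not isolated)
19 | 3,5-bis(methoxymethoxy)-4,6-diprenyl-1,2-didehydrobenzene | COCOC1=C(CC=C(C)C)C(OCOC)=C(CC=C(C)C)C#C1 | intermediate (not isolated)
20 | cesium 2-{[(S)-3-methoxy-1-[4-(methoxymethoxy)-3-prenylphenyl]-3-oxopropyl]oxy}-4,6-bis(methoxymethoxy)-3,5-diprenylbenzen-1-ide | CC(C)=CCc1cc([C@H](CC(=O)OC)Oc2c(CC=C(C)C)c(OCOC)c(CC=C(C)C)c(OCOC)[c-]2)ccc1OCOC.[Cs+] | intermediate (not isolated)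
21 | (2S)-5,7-bis(methoxymethoxy)-2-[4-(methoxymethoxy)-3-prenylphenyl]-6,8-diprenylchroman-4-one | CC(C)=CCc1cc([C@@H]2CC(=O)c3c(OCOC)c(CC=C(C)C)c(OCOC)c(CC=C(C)C)c3O2)ccc1OCOC | intermediate
22 | (2S)-5,7-dihydroxy-2-[4-hydroxy-3-(3-methylbut-2-en-1-yl)phenyl]-6,8-bis(3-methylbut-2-en-1-yl)-2,3-dihydro-4H-chromen-4-one | CC(C)=CCc1cc([C@@H]2CC(=O)c3c(O)c(CC=C(C)C)c(O)c(CC=C(C)C)c3O2)ccc1O | target

## Step count and least certain steps

Total: 12 steps. Longest linear sequence: 7 steps (steps 1, 2, 3, 4, 5, 11, 12); the ring B branch (steps 6 to 10, then 11 and 12) is equally long.

**Step 11 (key step, proposed new method).** Several processes can divert it: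
- retro-aldol cleavage of the unmasked alkoxide before it meets the aryne;
- proton transfer from the ester α-CH2 to the C4a carbanion, followed by β-elimination of the aryloxide;
- methoxide- or fluoride-induced opening of ring C in the product, with loss of configuration;
- ene reaction of the aryne with prenyl groups;
- partial attack of oxygen at C4a.

All follow from the fact that a basic, hindered aliphatic alkoxide is a slower aryne partner than a phenoxide, and that the product is base-sensitive.

The fallback uses known chemistry only; it sets out from 15 and 3 and comes back at 21. Transfer hydrogenation of 15 with RuCl[(R,R)-TsDPEN](p-cymene) would give methyl (R)-3-hydroxy-3-[4-(methoxymethoxy)-3-prenylphenyl]propanoate F1. TBSCl and imidazole would give its TBS ether F2, and MeNHOMe·HCl with i-PrMgCl would give the Weinreb amide F3. In parallel, 3 would be converted with MOMCl and NaH into 1,3,5-tris(methoxymethoxy)-2,4-diprenylbenzene F4. Lithiation of F4 with n-BuLi at its last ring C–H (between two MOM ethers) and addition to F3 would give the aryl ketone F5. TBAF buffered with AcOH would give the β-hydroxy ketone F6. Brief treatment with catalytic HCl in MeOH at 0 °C would free one of the two equivalent MOM ethers ortho to the carbonyl, a chelation-assisted cleavage, to give the 2'-hydroxy ketone F7. Mitsunobu closure (PPh3, DIAD, THF) would form O1–C2 with inversion of the (R)-carbinol and give 21.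

**Step 5.** On deprotonation, a phenol ortho to the C–Si bond can trigger a C-to-O silyl shift with loss of triflate, which is premature aryne release; the two phenols are also hindered, so alkylation may be slow enough for this to compete. The fallback avoids base altogether; it sets out from 9 and comes back at 22. Ethyl vinyl ether with catalytic PPTS in CH2Cl2 at 0 °C would give 3,5-bis(1-ethoxyethoxy)-2,4-diprenyl-6-(trimethylsilyl)phenyl triflate F8. The conditions of step 11 with 17 would give the corresponding flavanone F9, and the acid of step 12 would remove the two ethoxyethyl groups and the MOM group to give 22.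

**Step 1.** Alkylation can fail to stop at two groups, and O-alkylation and geminal C-dialkylation can occur, because each C-alkylation makes the ring more electron-rich; a difficult separation and a low throughput are likely. The fallback replaces the direct alkylation by directed metalation; it sets out from 1 and comes back at 3. MOMCl and NaH would give 1,3,5-tris(methoxymethoxy)benzene F10. n-BuLi followed by 2 would give 1,3,5-tris(methoxymethoxy)-2-prenylbenzene F11, and a second lithiation and alkylation with 2 would give the diprenyl compound F4. Dilute HCl in MeOH would then give 3.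

**Step 2.** Electrophilic bromine can add to a prenyl alkene with participation of the neighbouring phenol (bromoetherification), and the electron-rich ring can be over-brominated or dearomatised. The fallback introduces bromine as an electrophile towards an aryllithium and not towards a free polyphenol; it sets out from 3 and comes back at 4. MOMCl and NaH would give F4. n-BuLi and then 1,2-dibromotetrachloroethane would give 2-bromo-1,3,5-tris(methoxymethoxy)-4,6-diprenylbenzene F12, and dilute HCl in MeOH would give 4.

**Step 12.** Protonation of a prenyl alkene followed by attack of the ortho phenol would give chromans, and ionisation of the C2–O1 bond next to the electron-rich ring B would erode configuration; both grow with acid strength and time. The fallback replaces Brønsted acid solvolysis by silyl transfer; it sets out from 21 and comes back at 22. TMSOTf with 2,2'-bipyridyl in CH2Cl2 at 0 °C would exchange the three aryl MOM ethers for trimethylsilyl ethers, giving the tris(trimethylsilyl) ether F13, and water at neutral pH would hydrolyse F13 to 22.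

## Further compounds

F1 | step 11 | methyl (R)-3-hydroxy-3-[4-(methoxymethoxy)-3-prenylphenyl]propanoate | CC(C)=CCc1cc([C@H](O)CC(=O)OC)ccc1OCOC
F2 | step 11 | methyl (R)-3-(tert-butyldimethylsilyloxy)-3-[4-(methoxymethoxy)-3-prenylphenyl]propanoate | CC(C)=CCc1cc([C@H](O[Si](C)(C)C(C)(C)C)CC(=O)OC)ccc1OCOC
F3 | step 11 | (R)-3-(tert-butyldimethylsilyloxy)-N-methoxy-3-[4-(methoxymethoxy)-3-prenylphenyl]-N-methylpropanamide | CC(C)=CCc1cc([C@H](O[Si](C)(C)C(C)(C)C)CC(=O)N(C)OC)ccc1OCOC
F4 | step 11 | 1,3,5-tris(methoxymethoxy)-2,4-diprenylbenzene | COCOc1cc(OCOC)c(CC=C(C)C)c(OCOC)c1CC=C(C)C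
F5 | step 11 | (R)-3-(tert-butyldimethylsilyloxy)-3-[4-(methoxymethoxy)-3-prenylphenyl]-1-[2,4,6-tris(methoxymethoxy)-3,5-diprenylphenyl]propan-1-one | CC(C)=CCc1cc([C@H](O[Si](C)(C)C(C)(C)C)CC(=O)c2c(OCOC)c(CC=C(C)C)c(OCOC)c(CC=C(C)C)c2OCOC)ccc1OCOC
F6 | step 11 | (R)-3-hydroxy-3-[4-(methoxymethoxy)-3-prenylphenyl]-1-[2,4,6-tris(methoxymethoxy)-3,5-diprenylphenyl]propan-1-one | CC(C)=CCc1cc([C@H](O)CC(=O)c2c(OCOC)c(CC=C(C)C)c(OCOC)c(CC=C(C)C)c2OCOC)ccc1OCOC
F7 | step 11 | (R)-3-hydroxy-1-[2-hydroxy-4,6-bis(methoxymethoxy)-3,5-diprenylphenyl]-3-[4-(methoxymethoxy)-3-prenylphenyl]propan-1-one | CC(C)=CCc1cc([C@H](O)CC(=O)c2c(OCOC)c(CC=C(C)C)c(OCOC)c(CC=C(C)C)c2O)ccc1OCOC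
F8 | step 5 | 3,5-bis(1-ethoxyethoxy)-2,4-diprenyl-6-(trimethylsilyl)phenyl triflate (mixture of acetal diastereomers) | CCOC(C)Oc1c(CC=C(C)C)c(OC(C)OCC)c(CC=C(C)C)c(OS(=O)(=O)C(F)(F)F)c1[Si](C)(C)C
F9 | step 5 | (2S)-5,7-bis(1-ethoxyethoxy)-2-[4-(methoxymethoxy)-3-prenylphenyl]-6,8-diprenylchroman-4-one (mixture of acetal diastereomers) | CC(C)=CCc1cc([C@@H]2CC(=O)c3c(OC(C)OCC)c(CC=C(C)C)c(OC(C)OCC)c(CC=C(C)C)c3O2)ccc1OCOC
F10 | step 1 | 1,3,5-tris(methoxymethoxy)benzene | COCOc1cc(OCOC)cc(OCOC)c1
F11 | step 1 | 1,3,5-tris(methoxymethoxy)-2-prenylbenzene | COCOc1cc(OCOC)c(CC=C(C)C)c(OCOC)c1
F12 | step 2 | 2-bromo-1,3,5-tris(methoxymethoxy)-4,6-diprenylbenzene | COCOc1c(Br)c(OCOC)c(CC=C(C)C)c(OCOC)c1CC=C(C)C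
F13 | step 12 | (2S)-6,8-diprenyl-2-[3-prenyl-4-(trimethylsilyloxy)phenyl]-5,7-bis(trimethylsilyloxy)chroman-4-one | CC(C)=CCc1cc([C@@H]2CC(=O)c3c(O[Si](C)(C)C)c(CC=C(C)C)c(O[Si](C)(C)C)c(CC=C(C)C)c3O2)ccc1O[Si](C)(C)C
A1 | alternative 1 | (R)-3-(tert-butyldimethylsilyloxy)-3-[4-(methoxymethoxy)-3-prenylphenyl]-1-(2,4,6-trihydroxy-3,5-diprenylphenyl)propan-1-one | CC(C)=CCc1cc([C@H](O[Si](C)(C)C(C)(C)C)CC(=O)c2c(O)c(CC=C(C)C)c(O)c(CC=C(C)C)c2O)ccc1OCOC
A2 | alternative 1 | methyl (9R)-9-(tert-butyldimethylsilyloxy)-9-[4-(methoxymethoxy)-3-prenylphenyl]-3,5,7-trioxo-2,4-diprenylnonanoate | CC(C)=CCc1cc([C@H](O[Si](C)(C)C(C)(C)C)CC(=O)CC(=O)C(CC=C(C)C)C(=O)C(CC=C(C)C)C(=O)OC)ccc1OCOC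
A3 | alternative 2 | (S)-2-[4-(tert-butyldimethylsilyloxy)-3-prenylphenyl]-2,3-dihydro-4H-pyran-4-one | CC(C)=CCc1cc([C@@H]2CC(=O)C=CO2)ccc1O[Si](C)(C)C(C)(C)C
A4 | alternative 2 | 4-(tert-butyldimethylsilyloxy)-3-prenylbenzaldehyde | CC(C)=CCc1cc(C=O)ccc1O[Si](C)(C)C(C)(C)C
A5 | alternative 2 | Danishefsky's diene, (E)-1-methoxy-3-(trimethylsilyloxy)buta-1,3-diene | CO/C=C/C(=C)O[Si](C)(C)C
A6 | alternative 3 | (2S)-5,7-bis(tert-butyldimethylsilyloxy)-2-[4-(tert-butyldimethylsilyloxy)-3-prenylphenyl]-6,8-diprenylchroman-4-one | CC(C)=CCc1cc([C@@H]2CC(=O)c3c(O[Si](C)(C)C(C)(C)C)c(CC=C(C)C)c(O[Si](C)(C)C(C)(C)C)c(CC=C(C)C)c3O2)ccc1O[Si](C)(C)C(C)(C)C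
A7 | alternative 3 | 2-diazo-1-{2-[4-(tert-butyldimethylsilyloxy)-3-prenylbenzyloxy]-4,6-bis(tert-butyldimethylsilyloxy)-3,5-diprenylphenyl}ethan-1-one | CC(C)=CCc1cc(COc2c(CC=C(C)C)c(O[Si](C)(C)C(C)(C)C)c(CC=C(C)C)c(O[Si](C)(C)C(C)(C)C)c2C(=O)C=[N+]=[N-])ccc1O[Si](C)(C)C(C)(C)C
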